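The data come from a simulation with made-up constants; noise was put on by code.

I began with an easy step: I set the last target reading of each earlier closed flask beside its charge.

| setting | larch | ash | elm | north-east | east | south-west |
|---|---|---|---|---|---|---|
| starting material | 0.20 M | 0.20 M | 0.20 M | 0.20 M | 0.20 M (fed, over 1.60 h) | 0.20 M |
| protic impurity | 0.040 M | 0.027 M | 0.060 M | 0.0400 M | 0.0400 M | 0.0400 M |
| remark | run made earlier | run made earlier | run made earlier | a single well-mixed tank run continuously and read at steady state, 2.0 h in it on average | all but starting material at the start; starting material goes in evenly over 1.60 h, the run ends at 2.0 h | a closed flask charged with all of it at once and left for 2.0 h |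
| time |  |  |  |  | 2.0 h | 2.0 h |

| larch: time / min | larch: target / % | ash: time / h | ash: target / % | elm: time / h | elm: target / % |
|---|---|---|---|---|---|
| 12.0 | 38.4 | 0.417 | 68.5 | 0.417 | 59.5 |
| 25.0 | 66.5 | 0.833 | 85.5 | 0.833 | 70.8 |
| 40.0 | 77.2 | 1.33 | 86.2 | 1.33 | 70.7 |
| 50.0 | 79.2 | 1.50 | 83.9 | 1.50 | 71.0 |
| 60.0 | 79.4 | 2.00 | 86.5 | 2.00 | 69.6 |
| 80.0 | 80.7 | 2.50 | 87.4 | 2.50 | 71.3 |

(standard deviation of a reading: 1 percentage point)

- the stated concentrations are those of everything mixed, before any reaction; amounts are the same in each set-up
- the analysis behind the earlier runs scatters by 1 percentage point, standard deviation
- steps under discussion: starting material -> target; starting material + protic impurity -> quenched substrate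
- the feed brings no volume worth counting
- the earlier runs were made in a closed, stirred flask

- the set-up with the highest amount of target at the outlet or at the end, in percent of the starting material put in ("none" if the first two lie within 2 percentage points) (north-east / east / south-west / none)
- amount of target at the outlet or at the end, in percent of the starting material put in, north-east
- amount of target at the outlet or at the end, in percent of the starting material put in, east
- amount of target at the outlet or at the end, in percent of the starting material put in, south-west

Instead of reckoning the large yield, I reckoned the small correction to it, the loss, taking one starting material for each protic impurity charged. This gave Y, one minus the ratio of protic impurity charged to starting material charged, for south-west 80.0%: the quench plateau. Of the quench's partners the protic impurity is the smaller charge, with 0.0400 M against 0.20 M. Y gave 80.0% for larch, which read 80.7%; 86.5% for ash, which read 87.4%; and 70.0% for elm, which read 71.3%. The larch readings had reached 79.2% by 50.0 min, and the south-west flask stands longer, at 2.0 h, so I committed to Y for that flask.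

The forecast gave 74.8% for north-east, 80% for east and 80% for south-west, with best none. Its ground was: "The quench is therefore fast and stoichiometric".

The simulation gave 80.8% for north-east, 81.9% for east and 80.3% for south-west, so best was none, the top two lying 1 percentage point apart, within the margin of 2 points.

    starting material → target, rate k1*[starting material]/(1 + ([starting material]/sat1)) (0.0720 M, k = 0.140 /min)
    starting material + protic impurity → quenched substrate (k = 1.60 /M/min)

South-west gave 80.3% against Y of 80.0%. The north-east tank stood 6 points above the forecast's 74.8%, at 80.8%, with 5.55% of the starting material still at its outlet. For a neighbour of south-west charged with 0.068 M of protic impurity, Y is 66.0%, and that flask gave 67.3%.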